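**Retrosynthetic overview**
- The last bond made is the ring C quinone–oxygen bond: a ring B phenol, whose hydroxyl lies between the ring A aryloxy group and isopropyl, displaces bromide from 2-bromo-6-isopropyl-3-methyl-1,4-benzoquinone (made from thymol).
- That phenol comes from the ring B para-quinone by reduction and methylation of the less hindered hydroxyl; the quinone comes from para-oxidation of a simpler ring B phenol.
- Feature: ring B carries the ring A oxygen, a methyl and the methoxy group on three adjacent carbons, and its isopropyl carbon stands 1,3 to both oxygen-bearing carbons. This is the print of a 1-aryloxypropyne joined to a 3-isopropylcyclobutenone, so ring B is cut at C(methyl)–C(hydroxyl) and at C(aryloxy)–C(H) (Danheiser benzannulation).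
- The propynyl ether comes from 4-methoxythymol (carvacrol: O-methylation, para-bromination, Br to OH) and trichloroethylene; the cyclobutenone comes from 3-methylbut-1-yne and dichloroketene.
- Ring order: ring A is bought (carvacrol), ring B is built by the benzannulation, ring C is bought (thymol) and attached last.

Key step: step 8

Remark on the chemistry: the target has no stereocentre and no configured double bond, so no stereocontrol is needed. Carvacrol is assumed as the source of ring A, because para-bromination of its methyl ether fixes the hydroxyl/methoxy pattern of 4-methoxythymol without a regiochemical separation.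

Step 1
Reactants: 1 carvacrol (5-isopropyl-2-methylphenol)
Product: 2 carvacrol methyl ether (4-isopropyl-2-methoxy-1-methylbenzene)
Conditions: MeI, K2CO3, acetone, reflux
Reagents that add atoms: iodomethane, CI
Why: Williamson O-methylation of the phenoxide is routine and places the future ring A methoxy group next to the methyl group.

Step 2
Reactants: 2 carvacrol methyl ether
Product: 3 1-bromo-2-isopropyl-4-methoxy-5-methylbenzene
Conditions: NBS, MeCN, 0 °C → rt
Reagents that add atoms: N-bromosuccinimide, O=C1CCC(=O)N1Br
Why: Electrophilic aromatic bromination should go para to methoxy, because the only other methoxy-activated position is wedged between methoxy and isopropyl.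

Step 3
Reactants: 3 1-bromo-2-isopropyl-4-methoxy-5-methylbenzene
Product: 6 4-methoxythymol (2-isopropyl-4-methoxy-5-methylphenol), via aryllithium 4 (not isolated), via aryl boronate 5 (not isolated)
Conditions: n-BuLi, THF, −78 °C; B(OMe)3, −78 °C → rt; H2O2, aq NaOH, 0 °C → rt
Reagents that add atoms: hydrogen peroxide, OO
Why: Bromine–lithium exchange, borylation and boronate oxidation (1,2-aryl shift from boron to oxygen) put the hydroxyl exactly where bromine stood, ortho to isopropyl and para to methoxy.

Step 4
Reactants: 6 4-methoxythymol; 7 trichloroethylene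
Product: 9 1-[(E)-1,2-dichlorovinyloxy]-2-isopropyl-4-methoxy-5-methylbenzene, via dichloroacetylene 8 (not isolated)
Conditions: K2CO3, DMF, 70 °C
Reagents that add atoms: none
Why: Base-induced dehydrochlorination of trichloroethylene gives dichloroacetylene, and anti addition of the phenoxide gives the (E)-dichlorovinyl ether (the known preparation of aryl dichlorovinyl ethers); the aryl–O–C bond forms at an sp carbon, so the ortho isopropyl group should not interfere.

Step 5
Reactants: 9 1-[(E)-1,2-dichlorovinyloxy]-2-isopropyl-4-methoxy-5-methylbenzene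
Product: 12 1-isopropyl-5-methoxy-4-methyl-2-(prop-1-yn-1-yloxy)benzene, via chloroethynyl ether 10 (not isolated), via lithium acetylide 11 (not isolated)
Conditions: n-BuLi (2.2 equiv), THF, −78 → −40 °C; MeI, HMPA, −78 °C → rt
Reagents that add atoms: iodomethane, CI
Why: This is the established dichlorovinyl ether route to ynol ethers: lithiation and β-elimination of LiCl give the chloroalkyne, chlorine–lithium exchange gives the lithium alkynyl ether, and C-methylation with MeI/HMPA caps the alkyne.

Step 6
Reactants: 13 3-methylbut-1-yne; 14 trichloroacetyl chloride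
Product: 16 4,4-dichloro-3-isopropylcyclobut-2-en-1-one, via dichloroketene 15 (not isolated)
Conditions: Zn(Cu), Et2O/DME, rt, slow addition of 14, cold condenser
Reagents that add atoms: none
Why: [2+2] cycloaddition of dichloroketene (from zinc dechlorination of the acid chloride) to a terminal alkyne joins the terminal alkyne carbon to the ketene carbonyl carbon, so isopropyl ends at C3.

Step 7
Reactants: 16 4,4-dichloro-3-isopropylcyclobut-2-en-1-one
Product: 17 3-isopropylcyclobut-2-en-1-one
Conditions: Zn, AcOH, TMEDA, EtOH, 0 °C → rt
Reagents that add atoms: none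
Why: Zinc reductive dechlorination of the α,α-dichloroketone, buffered by TMEDA/AcOH so that the strained enone survives, is the standard access to 3-alkylcyclobutenones.

Step 8
Reactants: 12 1-isopropyl-5-methoxy-4-methyl-2-(prop-1-yn-1-yloxy)benzene; 17 3-isopropylcyclobut-2-en-1-one
Product: 22 3-(2-isopropyl-4-methoxy-5-methylphenoxy)-5-isopropyl-2-methylphenol, via vinylketene 18 (not isolated), via vinylcyclobutenone 19 (not isolated), via dienylketene 20 (not isolated), via cyclohexadienone 21 (not isolated)
Conditions: PhMe, 80 → 110 °C, sealed tube, Ar, 17 in excess; then KOH, MeOH, rt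
Reagents that add atoms: none
Why: On heating, cyclobutenone 17 should open by 4π electrocyclic cleavage to vinylketene 18, whose ketene C=C bond adds across the ynol ether triple bond in a [2+2] cycloaddition to give 4-vinylcyclobutenone 19; a second, reversible 4π opening gives dienylketene 20, and 6π electrocyclization to cyclohexadienone 21 followed by tautomerization gives phenol 22. This is the Danheiser benzannulation as practised with alkoxy- and siloxyalkynes. Ring B is thus closed by a pericyclic cascade ([2+2] cycloaddition, then 6π electrocyclization), which joins the methyl-bearing alkyne carbon to the future phenol carbon and the oxygen-bearing alkyne carbon to the former C2–H carbon of 17. No stereocentre remains in 22; the one in 19 is transient. The selectivity needed is the orientation of the [2+2] step, and the polarization of the ynol ether secures it: the methyl-bearing carbon is the nucleophilic terminus and attacks the ketene carbonyl carbon, which places methyl between hydroxyl and aryloxy. The aryloxy group has no β-hydrogen, so the retro-ene loss of alkene that limits alkyl ynol ethers at these temperatures cannot compete, and the KOH/MeOH treatment frees any phenol that excess vinylketene has O-acylated.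

Step 9
Reactants: 22 3-(2-isopropyl-4-methoxy-5-methylphenoxy)-5-isopropyl-2-methylphenol
Product: 23 3-(2-isopropyl-4-methoxy-5-methylphenoxy)-5-isopropyl-2-methyl-1,4-benzoquinone
Conditions: (KSO3)2NO (2.5 equiv), KH2PO4, H2O/acetone, rt
Reagents that add atoms: potassium nitrosodisulfonate (KSO3)2NO, [K+].[K+].[O]N(S(=O)(=O)[O-])S(=O)(=O)[O-]
Why: In the Teuber oxidation the phenoxyl radical is captured by a second nitroxide at the free para position (between aryloxy and isopropyl), and loss of imidodisulfonate gives the para-quinone; ring A has no free hydroxyl and should stay untouched.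

Step 10
Reactants: 23 3-(2-isopropyl-4-methoxy-5-methylphenoxy)-5-isopropyl-2-methyl-1,4-benzoquinone
Product: 24 3-(2-isopropyl-4-methoxy-5-methylphenoxy)-5-isopropyl-2-methylbenzene-1,4-diol
Conditions: Na2S2O4, THF/H2O, rt, Ar; crude product carried on under Ar
Reagents that add atoms: none
Why: Dithionite reduction of a quinone to its hydroquinone is fast and chemoselective.

Step 11
Reactants: 24 3-(2-isopropyl-4-methoxy-5-methylphenoxy)-5-isopropyl-2-methylbenzene-1,4-diol
Product: 25 2-(2-isopropyl-4-methoxy-5-methylphenoxy)-6-isopropyl-4-methoxy-3-methylphenol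
Conditions: MeI (1.05 equiv), K2CO3, degassed acetone, rt
Reagents that add atoms: iodomethane, CI
Why: Williamson methylation under steric control should take the hydroxyl flanked by methyl and hydrogen in preference to the one buried between the aryloxy and isopropyl groups (which is also hydrogen-bonded to the ether oxygen).

Step 12
Reactants: 26 thymol (2-isopropyl-5-methylphenol)
Product: 27 2,4-dibromo-6-isopropyl-3-methylphenol
Conditions: Br2 (2.1 equiv), AcOH, rt
Reagents that add atoms: bromine, BrBr
Why: Electrophilic bromination of the phenol fills its free ortho and para positions, the two most activated sites.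

Step 13
Reactants: 27 2,4-dibromo-6-isopropyl-3-methylphenol
Product: 28 2-bromo-6-isopropyl-3-methyl-1,4-benzoquinone
Conditions: CrO3, AcOH/H2O, 40 °C
Reagents that add atoms: chromium trioxide CrO3, O=[Cr](=O)=O; water, O (one of the two supplies the new carbonyl oxygen)
Why: Chromic acid oxidation of a 4-bromophenol to the para-quinone with ipso loss of the para bromine is the classical route to 2-haloquinones from 2,4-dihalophenols, and it leaves the bromine next to methyl in place.

Step 14
Reactants: 25 2-(2-isopropyl-4-methoxy-5-methylphenoxy)-6-isopropyl-4-methoxy-3-methylphenol; 28 2-bromo-6-isopropyl-3-methyl-1,4-benzoquinone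
Product: 29 2-[2-(2-isopropyl-4-methoxy-5-methylphenoxy)-6-isopropyl-4-methoxy-3-methylphenoxy]-6-isopropyl-3-methyl-1,4-benzoquinone (CNP0335608.0)
Conditions: Cs2CO3, MeCN, 0 °C → rt, Ar
Reagents that add atoms: none
Why: Addition–elimination (vinylogous acyl substitution) of the caesium phenoxide at the bromine-bearing quinone carbon should expel bromide and form the aryloxyquinone at the carbon between methyl and the carbonyl next to isopropyl.

**Compound list**
1 | carvacrol (5-isopropyl-2-methylphenol) | Cc1ccc(C(C)C)cc1O | starting material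
2 | carvacrol methyl ether (4-isopropyl-2-methoxy-1-methylbenzene) | COc1cc(C(C)C)ccc1C | intermediate
3 | 1-bromo-2-isopropyl-4-methoxy-5-methylbenzene | COc1cc(C(C)C)c(Br)cc1C | intermediate
4 | (2-isopropyl-4-methoxy-5-methylphenyl)lithium | [Li]c1cc(C)c(OC)cc1C(C)C | intermediate (not isolated)
5 | dimethyl (2-isopropyl-4-methoxy-5-methylphenyl)boronate | COB(OC)c1cc(C)c(OC)cc1C(C)C | intermediate (not isolated)
6 | 4-methoxythymol (2-isopropyl-4-methoxy-5-methylphenol) | COc1cc(C(C)C)c(O)cc1C | intermediate
7 | trichloroethylene | ClC=C(Cl)Cl | starting material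
8 | dichloroacetylene | ClC#CCl | intermediate (not isolated)
9 | 1-[(E)-1,2-dichlorovinyloxy]-2-isopropyl-4-methoxy-5-methylbenzene | Cl/C=C(/Cl)Oc1cc(C)c(OC)cc1C(C)C | intermediate
10 | 1-(chloroethynyloxy)-2-isopropyl-4-methoxy-5-methylbenzene | ClC#COc1cc(C)c(OC)cc1C(C)C | intermediate (not isolated)
11 | lithium (2-isopropyl-4-methoxy-5-methylphenoxy)acetylide | [Li]C#COc1cc(C)c(OC)cc1C(C)C | intermediate (not isolated)
12 | 1-isopropyl-5-methoxy-4-methyl-2-(prop-1-yn-1-yloxy)benzene | CC#COc1cc(C)c(OC)cc1C(C)C | intermediate
13 | 3-methylbut-1-yne | CC(C)C#C | starting material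
14 | trichloroacetyl chloride | ClC(Cl)(Cl)C(Cl)=O | starting material
15 | dichloroketene | ClC(Cl)=C=O | intermediate (not isolated)
16 | 4,4-dichloro-3-isopropylcyclobut-2-en-1-one | CC(C)C1=CC(=O)C1(Cl)Cl | intermediate
17 | 3-isopropylcyclobut-2-en-1-one | CC(C)C1=CC(=O)C1 | intermediate
18 | 4-methyl-3-methylidenepent-1-en-1-one (vinylketene) | O=C=CC(=C)C(C)C | intermediate (not isolated)
19 | 3-(2-isopropyl-4-methoxy-5-methylphenoxy)-2-methyl-4-(3-methylbut-1-en-2-yl)cyclobut-2-en-1-one (racemic) | CC1=C(Oc2cc(C)c(OC)cc2C(C)C)C(C(=C)C(C)C)C1=O | intermediate (not isolated)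
20 | (3E)-3-(2-isopropyl-4-methoxy-5-methylphenoxy)-2,6-dimethyl-5-methylidenehepta-1,3-dien-1-one (dienylketene, ketene and vinyl termini cis) | O=C=C(C)/C(Oc1cc(C)c(OC)cc1C(C)C)=C\C(=C)C(C)C | intermediate (not isolated)
21 | 3-(2-isopropyl-4-methoxy-5-methylphenoxy)-5-isopropyl-2-methylcyclohexa-2,4-dien-1-one | O=C1CC(C(C)C)=CC(Oc2cc(C)c(OC)cc2C(C)C)=C1C | intermediate (not isolated)
22 | 3-(2-isopropyl-4-methoxy-5-methylphenoxy)-5-isopropyl-2-methylphenol | COc1cc(C(C)C)c(Oc2cc(C(C)C)cc(O)c2C)cc1C | intermediate
23 | 3-(2-isopropyl-4-methoxy-5-methylphenoxy)-5-isopropyl-2-methyl-1,4-benzoquinone | CC1=C(Oc2cc(C)c(OC)cc2C(C)C)C(=O)C(C(C)C)=CC1=O | intermediate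
24 | 3-(2-isopropyl-4-methoxy-5-methylphenoxy)-5-isopropyl-2-methylbenzene-1,4-diol | Cc1c(O)cc(C(C)C)c(O)c1Oc1cc(C)c(OC)cc1C(C)C | intermediate
25 | 2-(2-isopropyl-4-methoxy-5-methylphenoxy)-6-isopropyl-4-methoxy-3-methylphenol | COc1cc(C(C)C)c(O)c(Oc2cc(C)c(OC)cc2C(C)C)c1C | intermediate
26 | thymol (2-isopropyl-5-methylphenol) | Cc1ccc(C(C)C)c(O)c1 | starting material
27 | 2,4-dibromo-6-isopropyl-3-methylphenol | Cc1c(Br)cc(C(C)C)c(O)c1Br | intermediate
28 | 2-bromo-6-isopropyl-3-methyl-1,4-benzoquinone | CC1=C(Br)C(=O)C(C(C)C)=CC1=O | intermediate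
29 | 2-[2-(2-isopropyl-4-methoxy-5-methylphenoxy)-6-isopropyl-4-methoxy-3-methylphenoxy]-6-isopropyl-3-methyl-1,4-benzoquinone (CNP0335608.0) | COc1cc(C(C)C)c(Oc2c(C)c(OC)cc(C(C)C)c2OC2=C(C)C(=O)C=C(C(C)C)C2=O)cc1C | target

**Step count**
Total: 14 steps. Longest linear sequence: 10 steps (steps 1–5, 8–11 and 14, from carvacrol); steps 6–7 and 12–13 are side branches.

**Steps most likely to fail**

1. Step 8 (benzannulation). The aryl ynol ether may capture the vinylketene too slowly, so that ketene dimerization and acylation of the product phenol outrun ring formation, or the second ring opening may not funnel into the 6π closure. Fallback: ring B is taken from thymol instead of being built. The fallback sets out from 6 and 28, both already on the route: the caesium phenoxide of 6 (Cs2CO3, MeCN, rt) should displace bromide from 28 by addition–elimination and give quinone 23 directly, since the aryloxy group of 23 sits on the very quinone carbon that carries bromine in 28. The route is rejoined at 23 and continues with step 10; no new compound is needed (F0).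

2. Step 14 (final aryloxyquinone formation). The electron-rich, doubly ortho-substituted phenoxide may transfer an electron to the bromoquinone (redox exchange and phenoxyl coupling) instead of adding at the hindered carbon. Fallback: ring C is built by repeating the benzannulation logic.
   - Setting out from 25, trichloroethylene and K2CO3 in DMF should give the (E)-1,2-dichlorovinyl ether F1.
   - n-BuLi should convert it, by way of the chloroethynyl ether F2 and the lithium acetylide F3, into a species that MeI/HMPA methylates to the prop-1-ynyl ether F4.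
   - Heating F4 with 17 in toluene should lead, through vinylketene 18, the 4-vinylcyclobutenone F5, the dienylketene F6 and the cyclohexadienone F7, to the phenol F8.
   - Oxidation of F8 with (KSO3)2NO at its free para position (between aryloxy and isopropyl) comes back to the route at 29.

3. Step 11 (monomethylation). Site selectivity may be lost (alkylation at the hindered hydroxyl or at both), made worse by re-oxidation of the hydroquinone by air under base. Fallback: the two oxygens are told apart by the order of their introduction instead of by sterics.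
   - Setting out from 22, Elbs persulfate oxidation (K2S2O8, aq KOH/pyridine, 5–20 °C) should place a sulfate ester para to the hydroxyl and give the potassium aryl sulfate F9.
   - The remaining free phenol is methylated in the same alkaline medium (Me2SO4) to the potassium methoxyaryl sulfate F10.
   - Hydrolysis of the sulfate ester with hot aq HCl comes back to the route at 25.

**Further compounds**
F0 | step 8 | none | none
F1 | step 14 | 1-[(E)-1,2-dichlorovinyloxy]-2-(2-isopropyl-4-methoxy-5-methylphenoxy)-6-isopropyl-4-methoxy-3-methylbenzene | Cl/C=C(/Cl)Oc1c(C(C)C)cc(OC)c(C)c1Oc2cc(C)c(OC)cc2C(C)C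
F2 | step 14 | 1-(chloroethynyloxy)-2-(2-isopropyl-4-methoxy-5-methylphenoxy)-6-isopropyl-4-methoxy-3-methylbenzene | ClC#COc1c(C(C)C)cc(OC)c(C)c1Oc2cc(C)c(OC)cc2C(C)C
F3 | step 14 | lithium [2-(2-isopropyl-4-methoxy-5-methylphenoxy)-6-isopropyl-4-methoxy-3-methylphenoxy]acetylide | [Li]C#COc1c(C(C)C)cc(OC)c(C)c1Oc2cc(C)c(OC)cc2C(C)C
F4 | step 14 | 2-(2-isopropyl-4-methoxy-5-methylphenoxy)-6-isopropyl-4-methoxy-3-methyl-1-(prop-1-yn-1-yloxy)benzene | CC#COc1c(C(C)C)cc(OC)c(C)c1Oc2cc(C)c(OC)cc2C(C)C
F5 | step 14 | 3-[2-(2-isopropyl-4-methoxy-5-methylphenoxy)-6-isopropyl-4-methoxy-3-methylphenoxy]-2-methyl-4-(3-methylbut-1-en-2-yl)cyclobut-2-en-1-one (racemic) | CC1=C(Oc2c(C(C)C)cc(OC)c(C)c2Oc3cc(C)c(OC)cc3C(C)C)C(C(=C)C(C)C)C1=O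
F6 | step 14 | (3E)-3-[2-(2-isopropyl-4-methoxy-5-methylphenoxy)-6-isopropyl-4-methoxy-3-methylphenoxy]-2,6-dimethyl-5-methylidenehepta-1,3-dien-1-one | O=C=C(C)/C(Oc1c(C(C)C)cc(OC)c(C)c1Oc2cc(C)c(OC)cc2C(C)C)=C\C(=C)C(C)C
F7 | step 14 | 3-[2-(2-isopropyl-4-methoxy-5-methylphenoxy)-6-isopropyl-4-methoxy-3-methylphenoxy]-5-isopropyl-2-methylcyclohexa-2,4-dien-1-one | O=C1CC(C(C)C)=CC(Oc2c(C(C)C)cc(OC)c(C)c2Oc3cc(C)c(OC)cc3C(C)C)=C1C
F8 | step 14 | 3-[2-(2-isopropyl-4-methoxy-5-methylphenoxy)-6-isopropyl-4-methoxy-3-methylphenoxy]-5-isopropyl-2-methylphenol | Cc1c(O)cc(C(C)C)cc1Oc2c(C(C)C)cc(OC)c(C)c2Oc3cc(C)c(OC)cc3C(C)C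
F9 | step 11 | potassium 2-(2-isopropyl-4-methoxy-5-methylphenoxy)-4-hydroxy-6-isopropyl-3-methylphenyl sulfate | [K+].Cc1c(O)cc(C(C)C)c(OS(=O)(=O)[O-])c1Oc1cc(C)c(OC)cc1C(C)C
F10 | step 11 | potassium 2-(2-isopropyl-4-methoxy-5-methylphenoxy)-6-isopropyl-4-methoxy-3-methylphenyl sulfate | [K+].COc1cc(C(C)C)c(OS(=O)(=O)[O-])c(Oc2cc(C)c(OC)cc2C(C)C)c1C
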